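(The earlier runs and the new flask stem from a simulated flask on assumed constants.)

**Equal fractions.** The ratio of monomer in chains at 20.0 h, violet over ochre, reads 1.06, although ochre was charged twice the free monomer. So I carry the ochre curve, as a fraction of the charge, over to the violet flask, which is the one asked about.

| setting | violet | ochre | flask |
|---|---|---|---|
| free monomer | 20 mM | 40 mM | 20 mM |
| pre-initiator | 40 µM | 40 µM | 40 µM |
| impurity | 4.3 µM | 4.3 µM | 4.3 µM |
| remark | the very flask that is asked about, followed so far | run made earlier |  |
| time |  |  | 50 h |

- violet (time / h: monomer in chains / %, free monomer / %): 5.00: 0, 99.2; 10.0: 1.1, 98.2; 15.0: 0.5, 96.9; 20.0: 5.0, 96.7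
- ochre (time / h: monomer in chains / %, free monomer / %): 6.00: 0, 101.8; 20.0: 4.7, 95.6; 30.0: 10.7, 91.3; 48.0: 32.3, 69.7

(standard deviation of a reading: 1 percentage point)

* average number of monomer units in a chain (chains begun, living or dead) at 50 h
* part of the free monomer that has reacted at 50 h

- the average divides the monomer in chains by the number of chains begun, living and dead together
- steps under discussion: free monomer + initiator -> living end + monomer in chains; free monomer + living end -> monomer in chains + living end; initiator + impurity -> spent initiator; pre-initiator -> initiator
- the earlier runs do not show the number of chains; that part of a forecast is a guess

**Frozen supply.** I freeze the supply of initiator from pre-initiator at its starting rate. In that picture impurity takes the first initiator, then living ends ramp linearly, and the log of the free monomer fraction grows as the square of the time past a delay (the induction period). I average each free monomer reading with the complement of its chains reading. In ochre the root of that log is then 0.319 at 30.0 h and 0.613 at 48.0 h, and the line through them meets zero at 10.4 h. I take the supply during that delay to equal the impurity charge, so the drain time, the delay times the pre-initiator charge over the impurity charge, reads 96.7 h.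

**Frozen numbers.** The line carried to 50 h gives a conversion of 34.1 %. I reckon chains begun as the time past the delay over the drain time, 0.410 of the pre-initiator charge, so my average is 416.

**Weak link.** The frozen supply is the weak link. If pre-initiator decays with the drain time as its time constant, the drained share less the impurity's share is 0.296, lower, and the average becomes 575. I commit to 34.1 % and an average between those two.

**The result.** The forecast says 600 and 31 %, both apart from mine, and of its chain count it says: “This is a guess.” The flask gives 445 and 32.5 %.

    free monomer + initiator → living end + monomer in chains (k = 0.840 M⁻¹ min⁻¹)
    free monomer + living end → monomer in chains + living end, rate k2*[living end]*[free monomer] (k = 20.0 M⁻¹ min⁻¹)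
    initiator + impurity → spent initiator (k = 40000 M⁻¹ min⁻¹)
    pre-initiator → initiator (k = 2.20 × 10⁻⁴ min⁻¹)

**Still moving.** Living ends in the flask at 50 h are 36.6 % of the pre-initiator charge. In the neighbour with a quarter of the impurity they are 44.4 %, where the drain time gives 0.376 to 0.490. The flask is not at rest: 52 % of its pre-initiator and 67 % of its free monomer remain. The drain time puts the pre-initiator after ten times the time at 0.568 %, and the flask then holds 0.136 %. By then the conversion is >99.9 %, and the average chain has grown from 445 to 646.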